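**Strategy.** Labdane numbering is used. Everything rests on replacing the C4–C5 bond of ring A (C1–C5, C10) by a C4–C10 bond: the precursor is a 1,2,2-trimethylcyclopentane (C1–C4, C10) whose quaternary C10 carries the C5 carbinol and the C6–C16 polyene chain. Ionising the C5 triflate should make the gem-dimethyl carbon C4 shift from C10 to C5. This one-carbon ring expansion forms ring A, sets C5 by inversion and unveils the C10 cation, which the C8=C9 alkene traps to close ring B before proton loss installs the C7=C8 alkene. The step exploits the two quaternary carbons C4 and C10 that flank C5–H in ring A and the trisubstituted C7=C8 alkene of ring B.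

Key step: step 6

Remark: the ring quaternary carbon of 3, 8, 9 and 10 (the later C10) is carried in both configurations, on the assumption that this is harmless because the centre becomes a planar cation in step 6.

**Step 1**
Reactants: 1 1-acetyl-2-methylcyclopent-1-ene
Product: 3 1-(1,2,2-trimethylcyclopentyl)ethan-1-one, via lithium enolate 2 (not isolated)
Conditions: Me2CuLi, Et2O, 0 °C; then MeI, HMPA, THF, 0 °C → rt
Reagents that add atoms: lithium dimethylcuprate [Li+].C[Cu-]C; iodomethane CI
Why: Cuprate conjugate addition to the tetrasubstituted enone gives the regiodefined enolate 2, and its C-methylation (enolate trapping) installs the second quaternary carbon, with no stereocontrol needed because this centre is ionised later.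

**Step 2**
Reactants: 4 geranyl acetate
Product: 5 (2E,6E)-8-hydroxy-3,7-dimethylocta-2,6-dien-1-yl acetate
Conditions: SeO2 (cat.), t-BuOOH, salicylic acid (cat.), CH2Cl2, rt
Reagents that add atoms: tert-butyl hydroperoxide CC(C)(C)OO (terminal oxidant, oxygen relayed by catalytic SeO2)
Why: Riley allylic oxidation (ene reaction then [2,3]-shift) should attack the (E)-methyl group of the electron-rich terminal alkene and spare the alkene deactivated by the allylic acetate.

**Step 3**
Reactants: 5 (2E,6E)-8-hydroxy-3,7-dimethylocta-2,6-dien-1-yl acetate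
Product: 6 (2E,6E)-8-bromo-3,7-dimethylocta-2,6-dien-1-yl acetate
Conditions: CBr4, PPh3, CH2Cl2, 0 °C
Reagents that add atoms: carbon tetrabromide BrC(Br)(Br)Br
Why: Appel bromination should convert the primary allylic alcohol into the bromide under neutral conditions without allylic transposition or loss of the acetate.

**Step 4**
Reactants: 3 1-(1,2,2-trimethylcyclopentyl)ethan-1-one; 6 (2E,6E)-8-bromo-3,7-dimethylocta-2,6-dien-1-yl acetate
Product: 8 (2E,6E)-3,7-dimethyl-10-oxo-10-(1,2,2-trimethylcyclopentyl)deca-2,6-dien-1-yl acetate, via kinetic lithium enolate 7 (not isolated)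
Conditions: LiN(iPr)2 (LDA), THF, −78 °C; then 6, −78 → −30 °C
Reagents that add atoms: none
Why: Ketone 3 can enolise only towards its CH3 group, and SN2 alkylation of enolate 7 by the primary allylic bromide should outrun attack on the acetate (enolate alkylation forming C6–C7).

**Step 5**
Reactants: 8 (2E,6E)-3,7-dimethyl-10-oxo-10-(1,2,2-trimethylcyclopentyl)deca-2,6-dien-1-yl acetate
Product: 9 (2E,6E,10R)-10-hydroxy-3,7-dimethyl-10-(1,2,2-trimethylcyclopentyl)deca-2,6-dien-1-yl acetate
Conditions: (S)-1-methyl-3,3-diphenyltetrahydro-1H,3H-pyrrolo[1,2-c][1,3,2]oxazaborole [(S)-Me-CBS] (0.2 equiv), catecholborane, toluene, −78 → −40 °C; MeOH quench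
Reagents that add atoms: none
Why: Corey–Bakshi–Shibata reduction, in which the (S)-oxazaborolidine differentiates the bulky tertiary ring substituent from the primary chain and should deliver hydride to give the (R)-carbinol (the later C5) in both ring epimers, while catecholborane at low temperature leaves the alkenes and the acetate untouched.

**Step 6**
Reactants: 9 (2E,6E,10R)-10-hydroxy-3,7-dimethyl-10-(1,2,2-trimethylcyclopentyl)deca-2,6-dien-1-yl acetate
Product: 11 (13E)-ent-labda-7,13-dien-15-yl acetate, via secondary triflate 10 (not isolated)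
Conditions: Tf2O, 2,6-di-tert-butyl-4-methylpyridine, CH2Cl2, −78 → −20 °C
Reagents that add atoms: none
Why: Proposed new method: Tf2O converts the neopentyl-type secondary alcohol into triflate 10, whose ionisation is assisted by the antiperiplanar C4–C10 bond, so that the quaternary C4 migrates from C10 to C5 with inversion at C5 (Wagner–Meerwein 1,2-shift) and leaves a tertiary cation at C10; the closest known reaction types are the solvolytic Wagner–Meerwein ring expansion of cyclopentylcarbinyl sulfonates and the cation–olefin cyclization of monocyclic 2,6,6-trimethylcyclohexyl cations to drimane-type decalins. Ring A arises by this one-carbon expansion of the cyclopentane, and ring B closes by 6-endo-trig attack of the (E)-C8=C9 alkene on the C10 cation through a chair transition state, after which the C8 cation loses H-7 to the pyridine base to give the C7=C8 alkene. C5 is set by the (R)-carbinol through the stereospecific inversion, and C10 and C9 are set relative to C5 by the chair-like closure with the C5 side arm equatorial (trans ring fusion, C10 methyl anti to H-5) and by the E geometry of the alkene (C11 equatorial). The step needs migration of C4 and not of C1 or the methyl group, which the higher migratory aptitude of the quaternary carbon and the relief of the congested C4–C10 bond should secure; it needs the cascade to stop at the bicycle, which the inductively deactivated allylic acetate alkene C13=C14 and the base should secure; and it needs endocyclic proton loss, which the axial H-7 aligned with the empty orbital at C8 should favour. Both C10 epimers of 9 should converge on the same cation because that centre becomes planar.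

**Step 7**
Reactants: 11 (13E)-ent-labda-7,13-dien-15-yl acetate
Product: 12 (13E)-ent-labda-7,13-dien-15-ol
Conditions: K2CO3, MeOH, rt
Reagents that add atoms: none
Why: Base-catalysed transesterification with methanol should free the primary allylic alcohol without touching either alkene.

**Step 8**
Reactants: 12 (13E)-ent-labda-7,13-dien-15-ol
Product: 13 (13R,14R)-13,14-epoxy-ent-labd-7-en-15-ol
Conditions: Ti(OiPr)4 (0.1 equiv), diisopropyl D-(−)-tartrate (0.12 equiv), t-BuOOH, 4 Å molecular sieves, CH2Cl2, −20 °C
Reagents that add atoms: tert-butyl hydroperoxide CC(C)(C)OO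
Why: Katsuki–Sharpless asymmetric epoxidation acts only on the allylic-alcohol alkene, and the D-(−)-tartrate should deliver oxygen under reagent control to the face that gives the (13R,14R)-epoxide (the mirror sense of geraniol with L-(+)-tartrate).

**Step 9**
Reactants: 13 (13R,14R)-13,14-epoxy-ent-labd-7-en-15-ol
Product: 14 (13S,14R)-ent-labd-7-ene-13,14,15-triol
Conditions: HClO4 (cat., aq.), THF/H2O, 0 °C → rt
Reagents that add atoms: water O
Why: Acid-catalysed epoxide hydrolysis, in which water should open the protonated epoxide at the tertiary C13 from the rear, inverting C13 to S and leaving C14 as R to give the anti triol.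

**Step 10**
Reactants: 14 (13S,14R)-ent-labd-7-ene-13,14,15-triol
Product: 15 (13S,14R)-14,15-diacetoxy-ent-labd-7-en-13-ol (CNP0545929.1)
Conditions: Ac2O, pyridine, rt
Reagents that add atoms: acetic anhydride CC(=O)OC(C)=O
Why: Acetylation with Ac2O/pyridine should esterify the primary and secondary hydroxyl groups and leave the hindered tertiary C13 hydroxyl free.

**Compound list**
1 | 1-acetyl-2-methylcyclopent-1-ene | CC(=O)C1=C(C)CCC1 | starting material
2 | lithium 1-(2,2-dimethylcyclopentylidene)ethan-1-olate | [Li+].[O-]C(C)=C1CCCC1(C)C | intermediate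
3 | 1-(1,2,2-trimethylcyclopentyl)ethan-1-one (racemic) | CC(=O)C1(C)CCCC1(C)C | intermediate
4 | geranyl acetate, (2E)-3,7-dimethylocta-2,6-dien-1-yl acetate | CC(=O)OC/C=C(\C)CCC=C(C)C | starting material
5 | (2E,6E)-8-hydroxy-3,7-dimethylocta-2,6-dien-1-yl acetate | CC(=O)OC/C=C(\C)CC/C=C(\C)CO | intermediate
6 | (2E,6E)-8-bromo-3,7-dimethylocta-2,6-dien-1-yl acetate | CC(=O)OC/C=C(\C)CC/C=C(\C)CBr | intermediate
7 | lithium 1-(1,2,2-trimethylcyclopentyl)ethen-1-olate | [Li+].[O-]C(=C)C1(C)CCCC1(C)C | intermediate
8 | (2E,6E)-3,7-dimethyl-10-oxo-10-(1,2,2-trimethylcyclopentyl)deca-2,6-dien-1-yl acetate (both ring configurations) | CC(=O)OC/C=C(\C)CC/C=C(\C)CCC(=O)C1(C)CCCC1(C)C | intermediate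
9 | (2E,6E,10R)-10-hydroxy-3,7-dimethyl-10-(1,2,2-trimethylcyclopentyl)deca-2,6-dien-1-yl acetate (both ring configurations) | CC(=O)OC/C=C(\C)CC/C=C(\C)CC[C@@H](O)C1(C)CCCC1(C)C | intermediate
10 | (2E,6E,10R)-3,7-dimethyl-10-[(trifluoromethanesulfonyl)oxy]-10-(1,2,2-trimethylcyclopentyl)deca-2,6-dien-1-yl acetate | CC(=O)OC/C=C(\C)CC/C=C(\C)CC[C@@H](OS(=O)(=O)C(F)(F)F)C1(C)CCCC1(C)C | intermediate
11 | (13E)-ent-labda-7,13-dien-15-yl acetate, (2E)-3-methyl-5-[(1R,4aR,8aR)-2,5,5,8a-tetramethyl-1,4,4a,5,6,7,8,8a-octahydronaphthalen-1-yl]pent-2-en-1-yl acetate | CC(=O)OC/C=C(\C)CC[C@@H]1C(C)=CC[C@@H]2C(C)(C)CCC[C@@]12C | intermediate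
12 | (13E)-ent-labda-7,13-dien-15-ol (5R,9R,10R) | OC/C=C(\C)CC[C@@H]1C(C)=CC[C@@H]2C(C)(C)CCC[C@@]12C | intermediate
13 | (5R,9R,10R,13R,14R)-13,14-epoxy-ent-labd-7-en-15-ol | OC[C@H]1O[C@]1(C)CC[C@@H]2C(C)=CC[C@@H]3C(C)(C)CCC[C@@]23C | intermediate
14 | (5R,9R,10R,13S,14R)-ent-labd-7-ene-13,14,15-triol | OC[C@@H](O)[C@@](C)(O)CC[C@@H]1C(C)=CC[C@@H]2C(C)(C)CCC[C@@]12C | intermediate
15 | (5R,9R,10R,13S,14R)-14,15-diacetoxy-ent-labd-7-en-13-ol (CNP0545929.1) | CC(=O)OC[C@@H](OC(C)=O)[C@@](C)(O)CC[C@@H]1C(C)=CC[C@@H]2C(C)(C)CCC[C@@]12C | target

**Totals.** Total step count: 10. Longest linear sequence: 9 steps (4 → 15 through steps 2, 3, 4, 5, 6, 7, 8, 9 and 10).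

**Steps most likely to fail**

Step 6 (Proposed new method). The ring-expanded C10 cation may lose a proton before the alkene captures it, a ring bond other than C4–C10 may migrate, or the final proton loss from C8 may be unselective between the endocyclic and exocyclic positions. The fallback uses known chemistry, sets out from 9 and comes back at 11, and separates ring expansion from ring closure. Alcohol 9 is converted with MsCl and Et3N into the mesylate F1. Solvolysis of the mesylate F1 in aqueous acetone buffered with CaCO3 is a Wagner–Meerwein ring expansion of a cyclopentylcarbinyl sulfonate in a nucleophilic medium, where water should capture the C10 cation; it should give the ring-expanded tertiary alcohol F2 with C5 already set. The tertiary alcohol F2 is then ionised separately with SnCl4 in CH2Cl2 at −78 °C, the known cation–olefin closure of a monocyclic 2,6,6-trimethylcyclohexyl precursor, to give 11.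

Step 1. Conjugate addition to the tetrasubstituted enone may be slow, and C-methylation of the congested copper-containing enolate may lose out to proton transfer. The fallback sets out from 1 and comes back at 3. Me2CuLi with Me3SiCl in THF at −78 °C (silyl-accelerated conjugate addition) should give the isolable silyl enol ether F3. Simmons–Smith cyclopropanation with Et2Zn and CH2I2 should convert it into the siloxycyclopropane F4. NaOH in aqueous methanol then opens the cyclopropanol towards the primary carbanion, which places the new methyl group on the ring carbon and gives 3.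

Step 4. Proton exchange between the product ketone and enolate 7 may lead to double alkylation, and acyl transfer from the acetate to the hard lithium enolate may compete. The fallback sets out from 3 and comes back at 8. C-acylation of 3 with NaH and dimethyl carbonate should give the β-keto ester F5. Its soft enolate (K2CO3, acetone) should be alkylated once by bromide 6 to give the alkylated keto ester F6 without touching the acetate. LiOH in aqueous THF, then gentle warming of the acidified solution, removes both ester groups with decarboxylation to give the hydroxy ketone F7. Ac2O in pyridine restores the acetate and gives 8.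

**Further compounds**
F1 | step 6 | (2E,6E,10R)-10-(methanesulfonyloxy)-3,7-dimethyl-10-(1,2,2-trimethylcyclopentyl)deca-2,6-dien-1-yl acetate | CC(=O)OC/C=C(\C)CC/C=C(\C)CC[C@@H](OS(C)(=O)=O)C1(C)CCCC1(C)C
F2 | step 6 | (2E,6E)-9-[(1R)-2-hydroxy-2,6,6-trimethylcyclohexyl]-3,7-dimethylnona-2,6-dien-1-yl acetate (both carbinol configurations) | CC(=O)OC/C=C(\C)CC/C=C(\C)CC[C@H]1C(C)(O)CCCC1(C)C
F3 | step 1 | {[1-(2,2-dimethylcyclopentylidene)ethyl]oxy}trimethylsilane | C[Si](C)(C)OC(C)=C1CCCC1(C)C
F4 | step 1 | trimethyl[(1,4,4-trimethylspiro[2.4]heptan-1-yl)oxy]silane (mixture of diastereomers) | C[Si](C)(C)OC1(C)CC12CCCC2(C)C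
F5 | step 4 | methyl 3-oxo-3-(1,2,2-trimethylcyclopentyl)propanoate | COC(=O)CC(=O)C1(C)CCCC1(C)C
F6 | step 4 | methyl (4E,8E)-10-acetoxy-4,8-dimethyl-2-[(1,2,2-trimethylcyclopentyl)carbonyl]deca-4,8-dienoate | CC(=O)OC/C=C(\C)CC/C=C(\C)CC(C(=O)OC)C(=O)C1(C)CCCC1(C)C
F7 | step 4 | (4E,8E)-10-hydroxy-4,8-dimethyl-1-(1,2,2-trimethylcyclopentyl)deca-4,8-dien-1-one | OC/C=C(\C)CC/C=C(\C)CCC(=O)C1(C)CCCC1(C)C
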